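**Retrosynthetic overview**
1. Polymatin A ⇐ late C8‑angeloylation and C9‑O‑desilylation; the angelate donor is made separately from tiglic acid.
2. The ten‑membered ring and the α‑methylene‑γ‑lactone are formed together in the last C–C bond‑forming step: intramolecular Cr(II) Barbier (Nozaki–Hiyama) macrocyclization C6–C7 of an enal / 2‑(bromomethyl)enoate, with lactonization in situ.
3. Seco‑precursor: the C7=C11(CO2Me)CH2Br unit comes from a Baylis–Hillman reaction and SN2′ bromination; the C1=C10(CO2Me) enoate comes from syn‑hydrostannation / iodination / carbonylation of a C1≡C10 alkyne.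
4. The alkyne comes from C1–C2 acetylide alkylation of an East dibromo‑olefin (C7–C10, both stereocentres from diethyl L‑tartrate) with a West homoallylic iodide (C2–C6, from but‑3‑yn‑1‑ol by Negishi carboalumination).

Assumptions: germacrane numbering is used (C6 lactone carbinol, C7 ring‑fusion CH, C8 angelate carbon, C9 carbinol, C10 bears CO2Me = C14, C11=C13 methylene, C12 lactone C=O). One‑pot two‑stage operations are counted as one step. TBS = tert‑butyldimethylsilyl, TES = triethylsilyl, PMB = 4‑methoxybenzyl.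

---

**East fragment (C7–C10)**

Step 1
Reactants: 1, diethyl L‑(+)‑tartrate
Product: 2, diethyl (2R,3R)‑2‑(TBSO)‑3‑hydroxybutanedioate
Conditions: TBSCl (1.0 equiv), imidazole, DMF, 0 °C
Reagents that add atoms: TBSCl, CC(C)(C)[Si](C)(C)Cl
Why: Monosilylation of a C2‑symmetric diol gives one product whichever OH reacts, and the second OH silylates much more slowly; both stereocentres (future C8, C9) come from the chiral pool.

Step 2
Reactants: 2
Product: 3, ethyl (2R,3S)‑2‑(TBSO)‑3,4‑dihydroxybutanoate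
Conditions: BH3·SMe2 (1.05 equiv), NaBH4 (5 mol %), THF, 0 °C→rt; MeOH
Reagents that add atoms: none
Why: Hydroxyl‑directed (Saito) borane reduction reduces only the ester α to the free OH via a cyclic alkoxyborane; the α‑silyloxy ester is untouched.

Step 3
Reactants: 3
Product: 4, ethyl (2R,3S)‑2‑(TBSO)‑3,4‑bis(TESO)butanoate
Conditions: TESCl (2.3 equiv), imidazole, DMAP (cat.), CH2Cl2, 0 °C→rt
Reagents that add atoms: TESCl, CC[Si](CC)(CC)Cl
Why: Standard silylation; this leaves C9‑OTBS and C8‑OTES orthogonal for the endgame.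

Step 4
Reactants: 4
Product: 5, (2R,3S)‑2‑(TBSO)‑3,4‑bis(TESO)butanal
Conditions: DIBAL‑H (1.1 equiv), CH2Cl2, −78 °C; Rochelle salt
Reagents that add atoms: none
Why: Partial reduction of an α‑silyloxy ester stops at the aldehyde through the chelated tetrahedral intermediate at −78 °C.

Step 5
Reactants: 5
Product: 6, (3S,4S)‑1,1‑dibromo‑3‑(TBSO)‑4,5‑bis(TESO)pent‑1‑ene
Conditions: CBr4, PPh3, Et3N, CH2Cl2, 0 °C
Reagents that add atoms: CBr4, BrC(Br)(Br)Br
Why: Corey–Fuchs (Ramirez) dibromo‑olefination is non‑basic, so the α‑silyloxy stereocentre is not epimerized; Et3N buffers HBr to protect the TES ethers.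

**West fragment (C2–C6, C15)**

Step 6
Reactants: 7, but‑3‑yn‑1‑ol
Product: 8, tert‑butyl(but‑3‑yn‑1‑yloxy)dimethylsilane
Conditions: TBSCl, imidazole, CH2Cl2, rt
Reagents that add atoms: TBSCl, CC(C)(C)[Si](C)(C)Cl
Why: Routine protection before carbometalation.

Step 7
Reactants: 8
Product: 9, (E)‑5‑(TBSO)‑3‑methylpent‑2‑en‑1‑ol
Conditions: Me3Al, Cp2ZrCl2 (0.25 equiv), CH2Cl2, 0 °C→rt; then n‑BuLi, THF, −78 °C; (CH2O)n, →rt
Reagents that add atoms: trimethylaluminium, C[Al](C)C; paraformaldehyde, C=O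
Why: Negishi Zr‑catalysed carboalumination is a syn Me–Al addition, and hydroxymethylation of the alkenyl alanate proceeds with retention, fixing the C4=C5 (E) geometry.

Step 8
Reactants: 9
Product: 10, (E)‑1‑(TBSO)‑5‑(PMBO)‑3‑methylpent‑3‑ene
Conditions: NaH, PMBCl, TBAI (cat.), THF/DMF, 0 °C→rt
Reagents that add atoms: PMBCl, COc1ccc(CCl)cc1
Why: Williamson etherification; the allylic PMB ether is later converted directly into the enal.

Step 9
Reactants: 10
Product: 11, (E)‑5‑(PMBO)‑3‑methylpent‑3‑en‑1‑ol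
Conditions: TBAF, THF, rt
Reagents that add atoms: none
Why: Fluoride desilylation; the PMB ether is inert.

Step 10
Reactants: 11
Product: 12, (E)‑5‑iodo‑1‑(PMBO)‑3‑methylpent‑2‑ene
Conditions: I2, PPh3, imidazole, CH2Cl2, 0 °C
Reagents that add atoms: iodine, II
Why: Appel iodination of the primary alcohol gives the C2 electrophile.

**Fragment union and elaboration**

Step 11
Reactants: 6 and 12
Product: 13, (2E,8S,9S)‑8‑(TBSO)‑1‑(PMBO)‑3‑methyl‑9,10‑bis(TESO)dec‑2‑en‑6‑yne
Conditions: 6, n‑BuLi (2.05 equiv), THF, −78→−20 °C; then 12, DMPU, −20 °C→rt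
Reagents that add atoms: none
Why: Second Corey–Fuchs stage (Fritsch–Buttenberg–Wiechell rearrangement) gives the lithium acetylide, which is alkylated (SN2) by the primary iodide to form C1–C2.

Step 12
Reactants: 13
Product: 14, (2E,6E,8R,9S)‑7‑iodo‑8‑(TBSO)‑1‑(PMBO)‑3‑methyl‑9,10‑bis(TESO)deca‑2,6‑diene
Conditions: Bu3SnH (1.5 equiv), PdCl2(PPh3)2 (3 mol %), THF, 0 °C→rt; then I2, CH2Cl2, 0 °C
Reagents that add atoms: iodine, II
Why: Pd‑catalysed syn‑hydrostannation of the propargylic ether puts tin on C10 (next to the oxygenated carbon) and H on C1, and iododestannylation occurs with retention, so C2 and C9 end up cis; the minor regioisomer is removed by chromatography.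

Step 13
Reactants: 14
Product: 15, methyl (2E,6E)‑2‑[(1S,2S)‑1‑(TBSO)‑2,3‑bis(TESO)propyl]‑8‑(PMBO)‑6‑methylocta‑2,6‑dienoate
Conditions: Pd(PPh3)4 (5 mol %), CO (1 atm), MeOH, Et3N, DMF, 55 °C
Reagents that add atoms: carbon monoxide, [C-]#[O+]; methanol, CO
Why: Pd‑catalysed methoxycarbonylation of the vinyl iodide proceeds with retention, giving the C1=C10 enoate with CO2Me trans to C2 as in the target.

Step 14
Reactants: 15
Product: 16, methyl (2E,6E)‑2‑[(1S,2R)‑1‑(TBSO)‑3‑oxo‑2‑(TESO)propyl]‑8‑(PMBO)‑6‑methylocta‑2,6‑dienoate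
Conditions: (COCl)2, DMSO, CH2Cl2, −78→−40 °C; Et3N, →0 °C
Reagents that add atoms: none
Why: Swern conditions oxidize a primary TES ether directly to the aldehyde while secondary TES, TBS and PMB ethers survive, unveiling C7 without a separate deprotection.

Step 15
Reactants: 16 and 17, methyl acrylate
Product: 18, Baylis–Hillman adduct, methyl (2E,6E)‑2‑[(1S,2S,3RS)‑1‑(TBSO)‑3‑hydroxy‑4‑(methoxycarbonyl)‑2‑(TESO)pent‑4‑enyl]‑8‑(PMBO)‑6‑methylocta‑2,6‑dienoate
Conditions: methyl acrylate (10 equiv, neat), DABCO (1 equiv), rt, 2–4 d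
Reagents that add atoms: none (17 is a reactant)
Why: Morita–Baylis–Hillman reaction; α‑oxygenated aldehydes are activated acceptors and the trisubstituted C10 enoate is inert to DABCO. The new C7 carbinol centre is irrelevant because it is erased in step 16.

Step 16
Reactants: 18
Product: 19, methyl (2E,6E)‑2‑[(1S,2S,3Z)‑5‑bromo‑4‑(methoxycarbonyl)‑1‑(TBSO)‑2‑(TESO)pent‑3‑enyl]‑8‑(PMBO)‑6‑methylocta‑2,6‑dienoate
Conditions: NBS, Me2S, CH2Cl2, −20 °C→rt
Reagents that add atoms: N‑bromosuccinimide, BrN1C(=O)CCC1=O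
Why: Corey–Kim‑type activation of the Baylis–Hillman alcohol followed by SN2′ bromide attack gives the 2‑(bromomethyl)‑2‑enoate with C8 trans to the ester (Z); the neutral conditions spare the silyl and PMB ethers.

Step 17
Reactants: 19
Product: 20, methyl (2E,6E)‑2‑[(1S,2S,3Z)‑5‑bromo‑4‑(methoxycarbonyl)‑1‑(TBSO)‑2‑(TESO)pent‑3‑enyl]‑6‑methyl‑8‑oxoocta‑2,6‑dienoate
Conditions: DDQ (3 equiv), CH2Cl2/pH 7 buffer (10:1), 0 °C→rt
Reagents that add atoms: none
Why: Oxidative PMB cleavage, then in situ DDQ oxidation of the liberated electron‑rich allylic alcohol to the (E)‑enal (any residual alcohol is finished with MnO2); the electron‑poor allylic positions and the bromide are untouched.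

Step 18
Reactants: 20
Product: 21, 9‑O‑TBS‑8‑O‑TES‑8‑deangeloyl‑polymatin A (6R,7S,8S,9S)
Conditions: CrCl2 (8 equiv), THF, syringe‑pump addition to 2 mM, rt; aq. NH4Cl
Reagents that add atoms: none
Why: Intramolecular Nozaki–Hiyama (Cr‑Barbier) allylation: the allyl‑Cr(III) attacks the enal 1,2 through its γ‑carbon (C7) in a cyclic transition state, and the C6 alkoxide lactonizes onto C12. In the ten‑membered transition state the C5 and C8 chains are expected to sit anti (trans‑lactone, 6R), by analogy with Cr‑mediated germacranolide closures. C8 is expected to control the face: H‑8 eclipses the allyl unit (A1,3 strain), C8–C9 is anti to the incoming carbonyl and OTES points outward, giving 7S.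

Step 19
Reactants: 21
Product: 22, 9‑O‑TBS‑8‑deangeloyl‑polymatin A (free 8‑OH)
Conditions: PPTS (cat.), MeOH/CH2Cl2, 0 °C
Reagents that add atoms: none
Why: Mild acid methanolysis removes the secondary TES ether much faster than the hindered secondary TBS ether and does not affect the lactone or enoate.

**Angelate donor**

Step 20
Reactants: 23, tiglic acid
Product: 24, rac‑(2R,3S)‑2,3‑dibromo‑2‑methylbutanoic acid
Conditions: Br2, CH2Cl2, 0 °C
Reagents that add atoms: bromine, BrBr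
Why: Stereospecific anti addition of Br2 to the cheap (E)‑acid.

Step 21
Reactants: 24
Product: 25, (Z)‑2‑bromobut‑2‑ene
Conditions: Na2CO3, H2O, 60 °C (product distilled out)
Reagents that add atoms: none
Why: Anti decarboxylative elimination (Grob‑type loss of CO2 and Br–) of the β‑bromo carboxylate is stereospecific and places Br cis to the C4 methyl.

Step 22
Reactants: 25
Product: 26, angelic acid, (Z)‑2‑methylbut‑2‑enoic acid
Conditions: t‑BuLi (2.1 equiv), Et2O, −78 °C; CO2; H3O+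
Reagents that add atoms: carbon dioxide, O=C=O
Why: Br/Li exchange and carboxylation of the configurationally stable vinyllithium occur with retention, giving the (Z)‑acid.

Step 23
Reactants: 26
Product: 27, angelic 2,4,6‑trichlorobenzoic anhydride
Conditions: 2,4,6‑trichlorobenzoyl chloride, Et3N, toluene, rt
Reagents that add atoms: 2,4,6‑trichlorobenzoyl chloride, O=C(Cl)c1c(Cl)cc(Cl)cc1Cl
Why: Yamaguchi mixed‑anhydride formation activates the acid without Z→E isomerization.

**Endgame**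

Step 24
Reactants: 22 and 27
Product: 28, 9‑O‑TBS‑polymatin A
Conditions: toluene, 80 °C
Reagents that add atoms: none
Why: Yamaguchi‑type acyl transfer: the alcohol attacks the less hindered angeloyl carbonyl, and the absence of nucleophilic catalysts avoids angelate→tiglate isomerization.

Step 25
Reactants: 28
Product: 29, polymatin A
Conditions: HF·pyridine, pyridine/THF, 0 °C→rt
Reagents that add atoms: none
Why: Fluoride desilylation under mildly acidic conditions frees 9‑OH without 8→9 acyl migration or conjugate addition to the α‑methylene lactone.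

---

**Compound list**

1 | diethyl L‑(+)‑tartrate | CCOC(=O)[C@H](O)[C@@H](O)C(=O)OCC | starting material
2 | diethyl (2R,3R)‑2‑(TBSO)‑3‑hydroxybutanedioate | CCOC(=O)[C@H](O[Si](C)(C)C(C)(C)C)[C@@H](O)C(=O)OCC | intermediate
3 | ethyl (2R,3S)‑2‑(TBSO)‑3,4‑dihydroxybutanoate | CCOC(=O)[C@H](O[Si](C)(C)C(C)(C)C)[C@@H](O)CO | intermediate
4 | ethyl (2R,3S)‑2‑(TBSO)‑3,4‑bis(TESO)butanoate | CCOC(=O)[C@H](O[Si](C)(C)C(C)(C)C)[C@@H](O[Si](CC)(CC)CC)CO[Si](CC)(CC)CC | intermediate
5 | (2R,3S)‑2‑(TBSO)‑3,4‑bis(TESO)butanal | O=C[C@H](O[Si](C)(C)C(C)(C)C)[C@@H](O[Si](CC)(CC)CC)CO[Si](CC)(CC)CC | intermediate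
6 | (3S,4S)‑1,1‑dibromo‑3‑(TBSO)‑4,5‑bis(TESO)pent‑1‑ene | BrC(Br)=C[C@H](O[Si](C)(C)C(C)(C)C)[C@@H](O[Si](CC)(CC)CC)CO[Si](CC)(CC)CC | intermediate
7 | but‑3‑yn‑1‑ol | C#CCCO | starting material
8 | tert‑butyl(but‑3‑yn‑1‑yloxy)dimethylsilane | C#CCCO[Si](C)(C)C(C)(C)C | intermediate
9 | (E)‑5‑(TBSO)‑3‑methylpent‑2‑en‑1‑ol | OC/C=C(\C)CCO[Si](C)(C)C(C)(C)C | intermediate
10 | (E)‑1‑(TBSO)‑5‑(PMBO)‑3‑methylpent‑3‑ene | COc1ccc(COC/C=C(\C)CCO[Si](C)(C)C(C)(C)C)cc1 | intermediate
11 | (E)‑5‑(PMBO)‑3‑methylpent‑3‑en‑1‑ol | COc1ccc(COC/C=C(\C)CCO)cc1 | intermediate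
12 | (E)‑5‑iodo‑1‑(PMBO)‑3‑methylpent‑2‑ene | COc1ccc(COC/C=C(\C)CCI)cc1 | intermediate
13 | (2E,8S,9S)‑8‑(TBSO)‑1‑(PMBO)‑3‑methyl‑9,10‑bis(TESO)dec‑2‑en‑6‑yne | COc1ccc(COC/C=C(\C)CCC#C[C@H](O[Si](C)(C)C(C)(C)C)[C@@H](O[Si](CC)(CC)CC)CO[Si](CC)(CC)CC)cc1 | intermediate
14 | (2E,6E,8R,9S)‑7‑iodo‑8‑(TBSO)‑1‑(PMBO)‑3‑methyl‑9,10‑bis(TESO)deca‑2,6‑diene | COc1ccc(COC/C=C(\C)CC/C=C(/I)[C@H](O[Si](C)(C)C(C)(C)C)[C@@H](O[Si](CC)(CC)CC)CO[Si](CC)(CC)CC)cc1 | intermediate
15 | methyl (2E,6E)‑2‑[(1S,2S)‑1‑(TBSO)‑2,3‑bis(TESO)propyl]‑8‑(PMBO)‑6‑methylocta‑2,6‑dienoate | COc1ccc(COC/C=C(\C)CC/C=C(/C(=O)OC)[C@H](O[Si](C)(C)C(C)(C)C)[C@@H](O[Si](CC)(CC)CC)CO[Si](CC)(CC)CC)cc1 | intermediate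
16 | methyl (2E,6E)‑2‑[(1S,2R)‑1‑(TBSO)‑3‑oxo‑2‑(TESO)propyl]‑8‑(PMBO)‑6‑methylocta‑2,6‑dienoate | COc1ccc(COC/C=C(\C)CC/C=C(/C(=O)OC)[C@H](O[Si](C)(C)C(C)(C)C)[C@@H](O[Si](CC)(CC)CC)C=O)cc1 | intermediate
17 | methyl acrylate | C=CC(=O)OC | starting material
18 | Baylis–Hillman adduct (C7 carbinol epimers) | COc1ccc(COC/C=C(\C)CC/C=C(/C(=O)OC)[C@H](O[Si](C)(C)C(C)(C)C)[C@@H](O[Si](CC)(CC)CC)C(O)C(=C)C(=O)OC)cc1 | intermediate
19 | (Z)‑2‑(bromomethyl)enoate, PMB ether | COc1ccc(COC/C=C(\C)CC/C=C(/C(=O)OC)[C@H](O[Si](C)(C)C(C)(C)C)[C@@H](O[Si](CC)(CC)CC)/C=C(\CBr)C(=O)OC)cc1 | intermediate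
20 | bromo‑enal seco‑precursor | O=C/C=C(\C)CC/C=C(/C(=O)OC)[C@H](O[Si](C)(C)C(C)(C)C)[C@@H](O[Si](CC)(CC)CC)/C=C(\CBr)C(=O)OC | intermediate
21 | 9‑O‑TBS‑8‑O‑TES‑8‑deangeloyl‑polymatin A | C=C1C(=O)O[C@@H]2/C=C(\C)CC/C=C(/C(=O)OC)[C@H](O[Si](C)(C)C(C)(C)C)[C@@H](O[Si](CC)(CC)CC)[C@@H]12 | intermediate
22 | 9‑O‑TBS‑8‑deangeloyl‑polymatin A | C=C1C(=O)O[C@@H]2/C=C(\C)CC/C=C(/C(=O)OC)[C@H](O[Si](C)(C)C(C)(C)C)[C@@H](O)[C@@H]12 | intermediate
23 | tiglic acid | C/C=C(\C)C(=O)O | starting material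
24 | rac‑(2R,3S)‑2,3‑dibromo‑2‑methylbutanoic acid (relative configuration shown) | C[C@H](Br)[C@](C)(Br)C(=O)O | intermediate
25 | (Z)‑2‑bromobut‑2‑ene | C/C=C(\Br)C | intermediate
26 | angelic acid | C/C=C(/C)C(=O)O | intermediate
27 | angelic 2,4,6‑trichlorobenzoic anhydride | C/C=C(/C)C(=O)OC(=O)c1c(Cl)cc(Cl)cc1Cl | intermediate
28 | 9‑O‑TBS‑polymatin A | C=C1C(=O)O[C@@H]2/C=C(\C)CC/C=C(/C(=O)OC)[C@H](O[Si](C)(C)C(C)(C)C)[C@@H](OC(=O)/C(C)=C\C)[C@@H]12 | intermediate
29 | polymatin A (6R,7S,8S,9S) | C=C1C(=O)O[C@@H]2/C=C(\C)CC/C=C(/C(=O)OC)[C@H](O)[C@@H](OC(=O)/C(C)=C\C)[C@@H]12 | target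

---

**Totals**
Total step count: 25 (three branches: 1–5, 6–10, 20–23; common trunk 11–19, 24, 25).
Longest linear sequence: 16 steps (1–5 → 11–19 → 24 → 25; the 6–10 branch gives an equal‑length path), which is 64 % of the total.

**Three steps most likely to fail**
1. Step 18, Cr‑mediated macrocyclization. Risks are oligomerization, 1,4‑elimination of the γ‑silyloxy allyl‑chromium, and the wrong C6/C7 diastereomer; the stereochemical outcome rests on analogy and a transition‑state model, not on a direct precedent with C8/C9 oxygenation.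
2. Step 12, regioselective hydrostannation. Tin may add at C1 instead of C10 next to the bulky OTBS carbon. Fallback: remove the C9 silyl group and use hydroxyl‑directed Ti‑catalysed hydromagnesiation of the free propargylic alcohol (i‑BuMgCl, Cp2TiCl2), trap the C10 vinylmagnesium with CO2, methylate, and re‑silylate C9; this replaces the tin/iodide/carbonylation sequence.
3. Step 15, Baylis–Hillman reaction on a hindered, base‑sensitive α,β‑bis(silyloxy) aldehyde. It may be slow, with C8 epimerization or β‑elimination. Fallback: tandem oxa‑Michael/Horner–Wadsworth–Emmons with trimethyl 2‑phosphonoacrylate and sodium 4‑methoxybenzyl oxide at low temperature to give the 2‑(PMBO‑methyl)enoate; the DDQ step then frees the C13 alcohol together with the enal, and Appel bromination (CBr4, PPh3) gives 20.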